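The numbers were chosen freely; the rest is arithmetic.

Late in this run, at 5.0 min, what I needed was how much dissolved partner the starting material had been exposed to, since each step using partner is first order in its concentration [B].

starting material 31 mM; second substrate 155 mM (in portions, 2); third substrate 31.0 mM; protic impurity 15.5 mM; solid reagent 77.5 mM; time 5.0 min; the portions of second substrate follow each other after 80 s, the first at the start

    starting material + partner → target (k1 = 0.289 /M/s)
    second substrate + partner → second product (k2 = 0.0181 /M/s)
    third substrate + partner → third product (k3 = 0.796 /M/s)
    second substrate + protic impurity → quenched substrate (k4 = 0.557 /M/s)
    solid reagent ⇌ partner, rate k5*(cs5 - [partner]) while solid is left; crystals form when [partner] > cs5 (cs5 = 29 mM, k5 = 0.00987 /s)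

- given per volume of solution although it is solid: solid reagent
- at the start none of the solid reagent is in solution
- the reaction counts as stopped when no species that holds the starting material changes by six tenths of a point or more over the second half of the time
- run time (flask): 5.0 min

1. which holds at 5.0 min: what has brought the reaction to rest, or that it has not come to rest (for what has run out or reacted, a solid counts together with what of it has only dissolved) (the partner has run out first / all of the starting material has reacted / it is still moving / forward and back rates have come level)
2. the target standing at 5.0 min, as a percentage of the starting material charged

My ladder began with the consumers of partner. At their charged concentrations, each step taken alone, third substrate took it with a half-life of 0.47 min, faster than starting material at 1.3 min and second substrate, with its whole charge counted as if present at once, at 4.1 min. Together, counting the whole charge of second substrate net of what the protic impurity takes, they formed a pseudo-first-order sink s = 2.17 /min.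

Dissolution came next, with its coefficient of 0.59 /min slower than s, so I took supply and use as balanced, which gave [B] = (coefficient × solubility)/(coefficient + s) = 6.22 mM, below the solubility of 29 mM.

I reckoned the substrates to run down more slowly than that balance set in, third substrate at 0.297 /min. That [B] held for the whole run gave a first exposure of 0.539, from which I reckoned s at the end of the run as 0.800 /min and [B] there as 12.3 mM. The mean of the two, 9.28 mM, gave 0.804 for the exposure x, the starting material's rate constant times the time integral of [B]; starting material left is exp(−x).

On the last rung, I reckoned about 58.2 mM of solid reagent dissolved by the end, less than the 77.5 mM charged. I therefore expected a run still moving, with target at 55.3%.

The forecast said it is still moving, with 53% (range 47% to 59%), on the ground that “the integrated exposure gives about half conversion of the starting material”; my figure stood higher.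

The simulation gave the verdict “it is still moving” and target at 51.5%.

The third substrate reading of 13.6% in this flask put the exposure at 0.724, against my 0.804, and that exposure leaves 48.5% of the starting material, where the flask held 48.5%. A neighbouring flask with 19 mM of solid reagent ended with solid at 0% and partner at 0.0267 mM. Dividing that flask's charge by the starting sink gave an exposure of 0.152 and target at 14.1%. That neighbouring flask held target at 17.2%.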